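The route rests on removing both carbon substituents of the benzene ring together: the C1–acetyl bond and the bond from C6 to the methylene that leads to pyrone C3. C1 and C6 are ortho neighbours and C1 lies beside oxygenated C2. A 3-alkoxyaryne returns exactly this pattern when it inserts into the acyl–Cα σ bond of a β-keto ester. One operation thus unites the arene with the (S)-configured 2-pyrone and sets the acetyl group. Its precursors are an ortho-silylaryl triflate (MOM ethers at C2 and C3, methoxy at C4) and a benzyl acetoacetate carrying the MOM-protected pyrone on its α-carbon. The surplus ester carbon leaves afterwards by hydrogenolysis and radical hydrodecarboxylation.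

Key step: step 15

Remarks on the chemistry
- Numbering used: benzene C1 (acetyl), C2 and C3 (OH), C4 (OMe), C5 (H), C6 (CH2). Pyrone O1, C2 (C=O), C3 (CH2Ar), C4 (OH), C6 (side chain).
- The carbinol centre of the target is (S) (O > CH2-pyrone > CH3 > H). It is bought with ethyl (S)-3-hydroxybutanoate, and its C–O bond is never broken.
- The ester-bearing carbon of the keto ester donor, of the insertion product and of the derived acid is an uncontrolled, enolisable stereocentre. These three compounds are handled as epimer mixtures and drawn without configuration there, and the carbon ends as CH2.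
- Assumption: the aryl(pyronyl)acetic acid is not counted on to lose CO2 on warming. Pyrone C3 is the α-carbon of the ring carbonyl system, so a carbanion on the attached carbon cannot be delocalised into it, and the doubly flanked acetyl group is twisted out of conjugation. A radical hydrodecarboxylation is therefore planned.
- Protecting-group logic: the ester is the only benzyl group and all four hydroxyls are MOM ethers. Hydrogenolysis then frees the acid alone, because a free pyrone 4-OH would lactonise onto it. One acid treatment ends the synthesis.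

Step 1
Reactants: 1 5-hydroxyvanillin (3,4-dihydroxy-5-methoxybenzaldehyde)
Product: 2 3-methoxy-4,5-bis(methoxymethoxy)benzaldehyde
Conditions: MOMCl (2.6 equiv), iPr2NEt (3 equiv), CH2Cl2, 0 °C to rt
Reagents that add atoms: chloromethyl methyl ether, COCCl
Why: O-alkylation of both phenols by the reactive chloromethyl ether (acetal-type ether formation) under amine base leaves the aldehyde alone and installs groups that later steer lithiation and fall off in mild acid.

Step 2
Reactants: 2 3-methoxy-4,5-bis(methoxymethoxy)benzaldehyde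
Product: 4 3-methoxy-4,5-bis(methoxymethoxy)phenol, via aryl formate 3 (not isolated)
Conditions: mCPBA (1.3 equiv), CH2Cl2, 0 °C to rt; then K2CO3 (0.2 equiv), MeOH, rt
Reagents that add atoms: 3-chloroperoxybenzoic acid, OOC(=O)c1cccc(Cl)c1
Why: Baeyer–Villiger oxidation with migration of the electron-rich aryl group gives the formate and base-catalysed transesterification with methanol frees the phenol, the peracid being chosen because an aldehyde without a free ortho or para hydroxyl does not undergo a Dakin reaction.

Step 3
Reactants: 4 3-methoxy-4,5-bis(methoxymethoxy)phenol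
Product: 5 3-methoxy-4,5-bis(methoxymethoxy)phenyl N-(propan-2-yl)carbamate
Conditions: iPrNCO (1.5 equiv), Et3N (0.2 equiv), CH2Cl2, rt
Reagents that add atoms: isopropyl isocyanate, CC(C)N=C=O
Why: Amine-catalysed addition of the phenol to the isocyanate (carbamoylation) gives the strongest oxygen-based director for lithiation in a form that mild base can remove later.

Step 4
Reactants: 5 3-methoxy-4,5-bis(methoxymethoxy)phenyl N-(propan-2-yl)carbamate
Product: 9 5-methoxy-3,4-bis(methoxymethoxy)-2-(trimethylsilyl)phenyl N-(propan-2-yl)carbamate, via N-silyl carbamate 6 (not isolated), via aryllithium 7 (not isolated), via doubly silylated carbamate 8 (not isolated)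
Conditions: TBSOTf (1.05 equiv), TMEDA (1.1 equiv), Et2O, 0 °C to rt; TMEDA (2 equiv), n-BuLi (2.1 equiv), −78 °C; TMSCl (3 equiv), −78 °C to rt; cold aq. NaHSO4 work-up
Reagents that add atoms: chlorotrimethylsilane, C[Si](C)(C)Cl (tert-butyldimethylsilyl triflate, CC(C)(C)[Si](C)(C)OS(=O)(=O)C(F)(F)F, supplies only the transient N-silyl group of 6 to 8)
Why: Directed ortho-metalation in which N-silylation masks the acidic N–H, both ring hydrogens are ortho to the carbamate but the one next to the chelating, more strongly directing OMOM group rather than the one next to OMe should be removed by n-BuLi/TMEDA, TMSCl quenches the aryllithium, and the N–Si bond is hydrolysed on work-up.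

Step 5
Reactants: 9 5-methoxy-3,4-bis(methoxymethoxy)-2-(trimethylsilyl)phenyl N-(propan-2-yl)carbamate
Product: 11 5-methoxy-3,4-bis(methoxymethoxy)-2-(trimethylsilyl)phenyl trifluoromethanesulfonate, via silylphenol 10 (not isolated)
Conditions: Et2NH (1.5 equiv), DBU (1.5 equiv), MeCN, 40 °C; then PhNTf2 (1.5 equiv), rt
Reagents that add atoms: N-phenylbis(trifluoromethanesulfonimide), O=S(=O)(N(c1ccccc1)S(=O)(=O)C(F)(F)F)C(F)(F)F
Why: E1cB cleavage of the secondary carbamate by DBU expels the phenoxide, diethylamine scavenges the isocyanate, and the phenoxide is sulfonylated in the same flask by the mild triflyl donor, which places silicon on the future C1 and triflate on the future C6.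

Step 6
Reactants: 12 ethyl (S)-3-hydroxybutanoate
Product: 13 ethyl (3S)-3-(methoxymethoxy)butanoate
Conditions: MOMCl (1.5 equiv), iPr2NEt (2 equiv), CH2Cl2, 0 °C to rt
Reagents that add atoms: chloromethyl methyl ether, COCCl
Why: Acetal-type O-alkylation under weak amine base does not touch the C–O bond of the stereocentre, so the (S) configuration of the chiral-pool ester is carried over, and an acetal, unlike a silyl ether, will survive fluoride.

Step 7
Reactants: 13 ethyl (3S)-3-(methoxymethoxy)butanoate
Product: 14 (3S)-N-methoxy-3-(methoxymethoxy)-N-methylbutanamide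
Conditions: MeNH(OMe)·HCl (1.6 equiv), iPrMgCl (3.2 equiv), THF, −20 to 0 °C
Reagents that add atoms: N,O-dimethylhydroxylamine hydrochloride, CNOC.Cl
Why: Ester aminolysis by the chloromagnesium amide made in situ proceeds at low temperature, where β-elimination of the alkoxy group does not compete and the stereocentre is not involved.

Step 8
Reactants: 15 2,2,6-trimethyl-4H-1,3-dioxin-4-one; 14 (3S)-N-methoxy-3-(methoxymethoxy)-N-methylbutanamide
Product: 17 2,2-dimethyl-6-[(4S)-4-(methoxymethoxy)-2-oxopentyl]-4H-1,3-dioxin-4-one, via lithium dienolate 16 (not isolated)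
Conditions: 15 (2 equiv), LiN(SiMe3)2 (2 equiv), THF, −78 °C; then 14, −78 to −30 °C; AcOH quench
Reagents that add atoms: none
Why: Vinylogous Claisen-type acylation in which the extended lithium enolate reacts through its γ-carbon with the N-methoxy-N-methylamide, an acyl donor that stops cleanly at the ketone stage.

Step 9
Reactants: 17 2,2-dimethyl-6-[(4S)-4-(methoxymethoxy)-2-oxopentyl]-4H-1,3-dioxin-4-one
Product: 19 4-hydroxy-6-[(2S)-2-(methoxymethoxy)propyl]-2H-pyran-2-one, via acylketene 18 (not isolated)
Conditions: PhMe, 110 °C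
Reagents that add atoms: none
Why: Thermal cycloreversion (retro-hetero-Diels–Alder) of the dioxinone releases acetone and an acylketene, which the enol oxygen of the remote ketone captures in a six-membered lactonisation to give the 4-hydroxy-2-pyrone under neutral conditions.

Step 10
Reactants: 19 4-hydroxy-6-[(2S)-2-(methoxymethoxy)propyl]-2H-pyran-2-one
Product: 20 4-hydroxy-3-iodo-6-[(2S)-2-(methoxymethoxy)propyl]-2H-pyran-2-one
Conditions: NIS (1.05 equiv), MeCN, 0 °C to rt, dark
Reagents that add atoms: N-iodosuccinimide, O=C1CCC(=O)N1I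
Why: Electrophilic iodination takes place at C3, the nucleophilic carbon of the cyclic enol flanked by the C2 carbonyl and the C4 hydroxyl.

Step 11
Reactants: 20 4-hydroxy-3-iodo-6-[(2S)-2-(methoxymethoxy)propyl]-2H-pyran-2-one
Product: 21 3-iodo-4-(methoxymethoxy)-6-[(2S)-2-(methoxymethoxy)propyl]-2H-pyran-2-one
Conditions: MOMCl (1.3 equiv), iPr2NEt (1.5 equiv), CH2Cl2, 0 °C
Reagents that add atoms: chloromethyl methyl ether, COCCl
Why: O-alkylation of the acidic vinylogous carboxylic acid by the hard chloromethyl ether should occur on the 4-oxygen, giving the 4-alkoxy-2-pyrone and blocking later furan or lactone formation by that oxygen.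

Step 12
Reactants: 15 2,2,6-trimethyl-4H-1,3-dioxin-4-one
Product: 22 5-iodo-2,2,6-trimethyl-4H-1,3-dioxin-4-one
Conditions: NIS (1.2 equiv), AcOH, rt, dark
Reagents that add atoms: N-iodosuccinimide, O=C1CCC(=O)N1I
Why: Electrophilic iodination of the enol-ether-type C5 position of the dioxinone functionalises what is the α-carbon of a masked acetoacetate.

Step 13
Reactants: 22 5-iodo-2,2,6-trimethyl-4H-1,3-dioxin-4-one; 21 3-iodo-4-(methoxymethoxy)-6-[(2S)-2-(methoxymethoxy)propyl]-2H-pyran-2-one
Product: 25 5-{4-(methoxymethoxy)-6-[(2S)-2-(methoxymethoxy)propyl]-2-oxo-2H-pyran-3-yl}-2,2,6-trimethyl-4H-1,3-dioxin-4-one, via magnesiated dioxinone 23 (not isolated), via zincated dioxinone 24 (not isolated)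
Conditions: 22 (1.4 equiv), iPrMgCl (1.45 equiv), THF, −30 °C; ZnCl2 (1.5 equiv), −30 to 0 °C; then 21, Pd2(dba)3 (2.5 mol %), SPhos (10 mol %), THF, 45 °C
Reagents that add atoms: none
Why: Iodine–magnesium exchange on the alkenyl iodide, transmetalation to zinc and Negishi coupling under zerovalent palladium with a bulky biarylphosphine join the masked acetoacetate α-carbon to pyrone C3 without any base that could eliminate the β-alkoxy group of the side chain.

Step 14
Reactants: 25 5-{4-(methoxymethoxy)-6-[(2S)-2-(methoxymethoxy)propyl]-2-oxo-2H-pyran-3-yl}-2,2,6-trimethyl-4H-1,3-dioxin-4-one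
Product: 27 benzyl 2-{4-(methoxymethoxy)-6-[(2S)-2-(methoxymethoxy)propyl]-2-oxo-2H-pyran-3-yl}-3-oxobutanoate, via acetyl(pyronyl)ketene 26 (not isolated)
Conditions: BnOH (3 equiv), PhMe, 110 °C, sealed tube
Reagents that add atoms: benzyl alcohol, OCc1ccccc1
Why: Thermal cycloreversion of the dioxinone gives the α-pyronyl acetylketene, which benzyl alcohol traps by addition to give the β-keto ester under neutral conditions.

Step 15
Reactants: 27 benzyl 2-{4-(methoxymethoxy)-6-[(2S)-2-(methoxymethoxy)propyl]-2-oxo-2H-pyran-3-yl}-3-oxobutanoate; 11 5-methoxy-3,4-bis(methoxymethoxy)-2-(trimethylsilyl)phenyl trifluoromethanesulfonate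
Product: 30 benzyl 2-[2-acetyl-5-methoxy-3,4-bis(methoxymethoxy)phenyl]-2-{4-(methoxymethoxy)-6-[(2S)-2-(methoxymethoxy)propyl]-2-oxo-2H-pyran-3-yl}acetate, via aryne 28 (not isolated), via benzocyclobutenoxide 29 (not isolated)
Conditions: 27 and CsF (4 equiv) pre-stirred, MeCN; 11 (1.5 equiv) added slowly, 60 to 80 °C
Reagents that add atoms: none
Why: Fluoride attacks silicon and triflate departs to give aryne 28 (triple bond C1–C6), the caesium enolate of 27 adds through its α-carbon to C6, and the C1 aryl anion closes on the adjacent acetyl carbonyl (4-exo-trig) to give benzocyclobutenoxide 29. Strain-driven retro-aldol opening of 29 cleaves the original acetyl–Cα bond, so the acetyl group ends on C1, the ester-stabilised benzylic anion is protonated, and the four-membered ring is only transient, no ring remaining closed. The closest known reaction type is the aryne acyl-alkylation of β-keto esters, which is documented for α-substituted and cyclic donors, the α-heteroaryl donor used here lying at the crowded end of that scope. Regioselectivity is required and is secured by the OMOM group on C2, whose inductive withdrawal distorts the aryne so that nucleophiles attack the remote carbon C6 and the negative charge develops on C1 next to oxygen. Chemoselectivity is required as well: the methyl ketone is the most electrophilic carbonyl within reach of the aryl anion (the ester is less so, and the pyrone C2 carbonyl is a deactivated vinylogous carbonate), and pre-forming the enolate lets carbon addition outrun Diels–Alder capture of the aryne by the trisubstituted pyrone diene. The new methine stereocentre arises without any controlling element, is epimerisable and disappears in step 17, while the remote (S)-carbinol centre is not touched.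

Step 16
Reactants: 30 benzyl 2-[2-acetyl-5-methoxy-3,4-bis(methoxymethoxy)phenyl]-2-{4-(methoxymethoxy)-6-[(2S)-2-(methoxymethoxy)propyl]-2-oxo-2H-pyran-3-yl}acetate
Product: 31 2-[2-acetyl-5-methoxy-3,4-bis(methoxymethoxy)phenyl]-2-{4-(methoxymethoxy)-6-[(2S)-2-(methoxymethoxy)propyl]-2-oxo-2H-pyran-3-yl}acetic acid
Conditions: H2 (1 atm), 10% Pd/C, EtOAc, rt, short reaction time
Reagents that add atoms: none
Why: Catalytic hydrogenolysis cleaves the only benzylic C–O bond of the molecule, while the MOM acetals, the 4-alkoxy-2-pyrone ring and the hindered, twisted aryl ketone should not be reduced at atmospheric pressure.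

Step 17
Reactants: 31 2-[2-acetyl-5-methoxy-3,4-bis(methoxymethoxy)phenyl]-2-{4-(methoxymethoxy)-6-[(2S)-2-(methoxymethoxy)propyl]-2-oxo-2H-pyran-3-yl}acetic acid
Product: 32 3-{[2-acetyl-5-methoxy-3,4-bis(methoxymethoxy)phenyl]methyl}-4-(methoxymethoxy)-6-[(2S)-2-(methoxymethoxy)propyl]-2H-pyran-2-one
Conditions: 9-mesityl-10-methylacridinium tetrafluoroborate (5 mol %), (4-ClC6H4S)2 (10 mol %), 2,6-lutidine (0.3 equiv), ClCH2CH2Cl, 450 nm LEDs, rt, N2
Reagents that add atoms: none
Why: Photoredox hydrodecarboxylation of an arylacetic acid, in which the excited acridinium oxidises the carboxylate, CO2 is lost to give a radical stabilised by both rings, and the arenethiol formed from the disulfide delivers the hydrogen atom, so the bridge becomes CH2 without relying on carbanion stability.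

Step 18
Reactants: 32 3-{[2-acetyl-5-methoxy-3,4-bis(methoxymethoxy)phenyl]methyl}-4-(methoxymethoxy)-6-[(2S)-2-(methoxymethoxy)propyl]-2H-pyran-2-one
Product: 33 penicanesin D, 3-[(2-acetyl-3,4-dihydroxy-5-methoxyphenyl)methyl]-4-hydroxy-6-[(2S)-2-hydroxypropyl]-2H-pyran-2-one
Conditions: HCl (2 M, from conc. aq. HCl), MeOH, 45 °C
Reagents that add atoms: none
Why: Acid-catalysed acetal exchange with methanol removes all four MOM groups by cleavage of their O–CH2–O bonds, so the aryl methyl ether stays and the carbinol C–O bond, and with it the (S) configuration, is retained.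

Compound list
1 | 5-hydroxyvanillin (3,4-dihydroxy-5-methoxybenzaldehyde) | COc1cc(C=O)cc(O)c1O | starting material
2 | 3-methoxy-4,5-bis(methoxymethoxy)benzaldehyde | COCOc1cc(C=O)cc(OC)c1OCOC | intermediate
3 | 3-methoxy-4,5-bis(methoxymethoxy)phenyl formate (formed in the flask) | COCOc1cc(OC=O)cc(OC)c1OCOC | intermediate
4 | 3-methoxy-4,5-bis(methoxymethoxy)phenol | COCOc1cc(O)cc(OC)c1OCOC | intermediate
5 | 3-methoxy-4,5-bis(methoxymethoxy)phenyl N-(propan-2-yl)carbamate | COCOc1cc(OC(=O)NC(C)C)cc(OC)c1OCOC | intermediate
6 | N-(tert-butyldimethylsilyl) derivative of 5 (formed in the flask) | COCOc1cc(OC(=O)N(C(C)C)[Si](C)(C)C(C)(C)C)cc(OC)c1OCOC | intermediate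
7 | aryllithium from 6, lithium on the ring carbon between the carbamate-bearing and the OMOM-bearing carbons (formed in the flask) | COCOc1c(OC)cc(OC(=O)N(C(C)C)[Si](C)(C)C(C)(C)C)c([Li])c1OCOC | intermediate
8 | N-(tert-butyldimethylsilyl) derivative of 9 (formed in the flask) | COCOc1c(OC)cc(OC(=O)N(C(C)C)[Si](C)(C)C(C)(C)C)c([Si](C)(C)C)c1OCOC | intermediate
9 | 5-methoxy-3,4-bis(methoxymethoxy)-2-(trimethylsilyl)phenyl N-(propan-2-yl)carbamate | COCOc1c(OC)cc(OC(=O)NC(C)C)c([Si](C)(C)C)c1OCOC | intermediate
10 | 5-methoxy-3,4-bis(methoxymethoxy)-2-(trimethylsilyl)phenol (formed in the flask) | COCOc1c(OC)cc(O)c([Si](C)(C)C)c1OCOC | intermediate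
11 | 5-methoxy-3,4-bis(methoxymethoxy)-2-(trimethylsilyl)phenyl trifluoromethanesulfonate | COCOc1c(OC)cc(OS(=O)(=O)C(F)(F)F)c([Si](C)(C)C)c1OCOC | intermediate
12 | ethyl (S)-3-hydroxybutanoate | CCOC(=O)C[C@H](C)O | starting material
13 | ethyl (3S)-3-(methoxymethoxy)butanoate | CCOC(=O)C[C@H](C)OCOC | intermediate
14 | (3S)-N-methoxy-3-(methoxymethoxy)-N-methylbutanamide | CON(C)C(=O)C[C@H](C)OCOC | intermediate
15 | 2,2,6-trimethyl-4H-1,3-dioxin-4-one | CC1=CC(=O)OC(C)(C)O1 | starting material
16 | lithium 2,2-dimethyl-6-methylidene-6H-1,3-dioxin-4-olate (formed in the flask) | C=C1C=C(O[Li])OC(C)(C)O1 | intermediate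
17 | 2,2-dimethyl-6-[(4S)-4-(methoxymethoxy)-2-oxopentyl]-4H-1,3-dioxin-4-one | CC1(C)OC(=O)C=C(CC(=O)C[C@H](C)OCOC)O1 | intermediate
18 | (7S)-7-(methoxymethoxy)oct-1-ene-1,3,5-trione, the acylketene (formed in the flask) | O=C=CC(=O)CC(=O)C[C@H](C)OCOC | intermediate
19 | 4-hydroxy-6-[(2S)-2-(methoxymethoxy)propyl]-2H-pyran-2-one | O=c1cc(O)cc(C[C@H](C)OCOC)o1 | intermediate
20 | 4-hydroxy-3-iodo-6-[(2S)-2-(methoxymethoxy)propyl]-2H-pyran-2-one | O=c1oc(C[C@H](C)OCOC)cc(O)c1I | intermediate
21 | 3-iodo-4-(methoxymethoxy)-6-[(2S)-2-(methoxymethoxy)propyl]-2H-pyran-2-one | O=c1oc(C[C@H](C)OCOC)cc(OCOC)c1I | intermediate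
22 | 5-iodo-2,2,6-trimethyl-4H-1,3-dioxin-4-one | CC1=C(I)C(=O)OC(C)(C)O1 | intermediate
23 | (2,2,6-trimethyl-4-oxo-4H-1,3-dioxin-5-yl)magnesium chloride (formed in the flask) | CC1=C([Mg]Cl)C(=O)OC(C)(C)O1 | intermediate
24 | (2,2,6-trimethyl-4-oxo-4H-1,3-dioxin-5-yl)zinc chloride (formed in the flask) | CC1=C([Zn]Cl)C(=O)OC(C)(C)O1 | intermediate
25 | 5-{4-(methoxymethoxy)-6-[(2S)-2-(methoxymethoxy)propyl]-2-oxo-2H-pyran-3-yl}-2,2,6-trimethyl-4H-1,3-dioxin-4-one | CC1=C(C(=O)OC(C)(C)O1)c1c(OCOC)cc(C[C@H](C)OCOC)oc1=O | intermediate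
26 | acetyl{4-(methoxymethoxy)-6-[(2S)-2-(methoxymethoxy)propyl]-2-oxo-2H-pyran-3-yl}ketene (formed in the flask) | CC(=O)C(=C=O)c1c(OCOC)cc(C[C@H](C)OCOC)oc1=O | intermediate
27 | benzyl 2-{4-(methoxymethoxy)-6-[(2S)-2-(methoxymethoxy)propyl]-2-oxo-2H-pyran-3-yl}-3-oxobutanoate (epimers at C2 of the butanoate, partly enol) | CC(=O)C(C(=O)OCc1ccccc1)c1c(OCOC)cc(C[C@H](C)OCOC)oc1=O | intermediate
28 | 5-methoxy-3,4-bis(methoxymethoxy)benzyne, triple bond between the future C1 and C6 (formed in the flask) | COCOC1=C(OCOC)C(OC)=CC#C1 | intermediate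
29 | caesium benzocyclobutenoxide: four-membered ring made of aryl C1, the former acetyl carbon (CH3, O−), the former α-carbon (CO2Bn, pyronyl) and aryl C6 (formed in the flask) | COCOc1c(OC)cc2c(c1OCOC)C(C)([O-])C2(C(=O)OCc1ccccc1)c1c(OCOC)cc(C[C@H](C)OCOC)oc1=O.[Cs+] | intermediate
30 | benzyl 2-[2-acetyl-5-methoxy-3,4-bis(methoxymethoxy)phenyl]-2-{4-(methoxymethoxy)-6-[(2S)-2-(methoxymethoxy)propyl]-2-oxo-2H-pyran-3-yl}acetate (epimers at the methine carbon) | COCOc1c(OC)cc(C(C(=O)OCc2ccccc2)c2c(OCOC)cc(C[C@H](C)OCOC)oc2=O)c(C(C)=O)c1OCOC | intermediate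
31 | 2-[2-acetyl-5-methoxy-3,4-bis(methoxymethoxy)phenyl]-2-{4-(methoxymethoxy)-6-[(2S)-2-(methoxymethoxy)propyl]-2-oxo-2H-pyran-3-yl}acetic acid (epimers at the methine carbon) | COCOc1c(OC)cc(C(C(=O)O)c2c(OCOC)cc(C[C@H](C)OCOC)oc2=O)c(C(C)=O)c1OCOC | intermediate
32 | 3-{[2-acetyl-5-methoxy-3,4-bis(methoxymethoxy)phenyl]methyl}-4-(methoxymethoxy)-6-[(2S)-2-(methoxymethoxy)propyl]-2H-pyran-2-one | COCOc1c(OC)cc(Cc2c(OCOC)cc(C[C@H](C)OCOC)oc2=O)c(C(C)=O)c1OCOC | intermediate
33 | penicanesin D, 3-[(2-acetyl-3,4-dihydroxy-5-methoxyphenyl)methyl]-4-hydroxy-6-[(2S)-2-hydroxypropyl]-2H-pyran-2-one | COc1cc(Cc2c(O)cc(C[C@H](C)O)oc2=O)c(C(C)=O)c(O)c1O | target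

Total step count: 18. Longest linear sequence: 12 steps (steps 6 to 11, then 13 to 18, from 12). The aryne branch (steps 1 to 5) and step 12 run in parallel.

Steps most likely to fail

Step 15. Several processes could defeat the insertion:
- Addition of the crowded, strongly stabilised enolate to the aryne may be slow.
- The aryl anion may be protonated before it closes, stopping at simple α-arylation.
- The aryl anion may close in a five-membered mode on the pyrone carbonyl or on pyrone C4.
- The pyrone diene may capture the aryne in a Diels–Alder reaction.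
- The donor enolate oxygen may displace the 4-alkoxy group.

The fallback sets out from 2 and 19 and rejoins the route at 33. It replaces the aryne by a Knoevenagel condensation with transfer hydrogenation. Aldehyde 2 is masked in the flask with LiN(Me)CH2CH2NMe2 (THF, −20 °C) as the lithium α-amino alkoxide F1. n-BuLi then removes the ring hydrogen between that group and the OMOM group to give the ring-lithiated amino alkoxide F2. N-methoxy-N-methylacetamide followed by aqueous NH4Cl gives 2-acetyl-5-methoxy-3,4-bis(methoxymethoxy)benzaldehyde F3. F3, 19 and diethyl 1,4-dihydro-2,6-dimethylpyridine-3,5-dicarboxylate (Hantzsch ester) are stirred with catalytic L-proline in CH2Cl2 at rt. They condense to the 3-arylidenepyran-2,4-dione F4, which hydride transfer reduces in the same flask to the 3-arylmethyl-4-hydroxypyrone F5. The acid treatment of step 18 then removes its three MOM groups and gives 33.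

Step 13. Each coupling partner is flanked on both sides, so transmetalation and reductive elimination may be slow. Protodemetalation, reduction of the iodide or homocoupling could then take over. The fallback sets out from 21 and rejoins the route at 27. It is a copper-catalysed Hurtley-type α-arylation of benzyl acetoacetate (CC(=O)CC(=O)OCc1ccccc1) with 21. The conditions are CuI (20 mol %), L-proline (40 mol %), Cs2CO3, DMSO, 40 °C. The lactone carbonyl next to the C–I bond can assist copper, and the low temperature avoids retro-Claisen loss of the acetyl group. No compound outside the list is made (F0), and steps 12 and 14 become unnecessary.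

Step 17. Three processes could interfere:
- Hydrogen-atom transfer to the crowded, stabilised radical may be sluggish, leading to dimerisation or capture by the thiyl radical.
- The photocatalyst may oxidise the electron-rich arene unproductively.
- The acid may rest as a cyclic lactol with the neighbouring acetyl group.

The fallback sets out from 31 and rejoins the route at 32. It generates the radical by reduction instead of oxidation. Acid 31 is coupled with N-hydroxyphthalimide (diisopropylcarbodiimide, DMAP cat., CH2Cl2) to give the N-(acyloxy)phthalimide F6. F6 is then irradiated (blue LEDs) with Ru(bpy)3(PF6)2 (1 mol %) and Hantzsch ester (1.5 equiv) in CH2Cl2. Single-electron reduction, N–O cleavage and loss of CO2 give the same radical, which takes hydrogen from the weak C–H bond of the dihydropyridine.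

Further compounds
F1 | step 15 | lithium α-amino alkoxide from 2 and lithium N,N,N'-trimethylethylenediamide | COCOc1cc(C(O[Li])N(C)CCN(C)C)cc(OC)c1OCOC
F2 | step 15 | ring-lithiated amino alkoxide, lithium on the carbon between the masked aldehyde and the OMOM group | COCOc1c(OC)cc(C(O[Li])N(C)CCN(C)C)c([Li])c1OCOC
F3 | step 15 | 2-acetyl-5-methoxy-3,4-bis(methoxymethoxy)benzaldehyde | COCOc1c(OC)cc(C=O)c(C(C)=O)c1OCOC
F4 | step 15 | 3-{[2-acetyl-5-methoxy-3,4-bis(methoxymethoxy)phenyl]methylidene}-6-[(2S)-2-(methoxymethoxy)propyl]-2H-pyran-2,4(3H)-dione | COCOc1c(OC)cc(C=C2C(=O)C=C(C[C@H](C)OCOC)OC2=O)c(C(C)=O)c1OCOC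
F5 | step 15 | 3-{[2-acetyl-5-methoxy-3,4-bis(methoxymethoxy)phenyl]methyl}-4-hydroxy-6-[(2S)-2-(methoxymethoxy)propyl]-2H-pyran-2-one | COCOc1c(OC)cc(Cc2c(O)cc(C[C@H](C)OCOC)oc2=O)c(C(C)=O)c1OCOC
F0 | step 13 | none | none
F6 | step 17 | 1,3-dioxoisoindolin-2-yl ester of acid 31 | COCOc1c(OC)cc(C(C(=O)ON2C(=O)c3ccccc3C2=O)c2c(OCOC)cc(C[C@H](C)OCOC)oc2=O)c(C(C)=O)c1OCOC
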